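The earlier runs and the new flask were computed for an exercise.

The solid substrate enters this flask undissolved, and the coupling partner waits for it in solution.

| flask | solid substrate | coupling partner | remark | time |
|---|---|---|---|---|
| green | 0.070 M | 0.10 M | run made earlier |  |
| ochre | 0.11 M | 0.10 M | run made earlier |  |
| violet | 0.050 M | 0.15 M | run made earlier |  |
| flask | 0.050 M | 0.100 M |  | 1.5 h |

| run | time / min | target / % |
|---|---|---|
| green | 20.0 | 6 |
| green | 40.0 | 4 |
| green | 50.0 | 6 |
| green | 80.0 | 2 |
| green | 90.0 | 1 |
| green | 120 | 4 |
| ochre | 8.00 | 6 |
| ochre | 15.0 | 5 |
| ochre | 25.0 | 2 |
| ochre | 40.0 | 4 |
| ochre | 60.0 | 5 |
| ochre | 120 | 3 |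
| violet | 20.0 | 15 |
| violet | 40.0 | 6 |
| violet | 60.0 | 4 |
| violet | 80.0 | 4 |
| violet | 120 | 3 |

(standard deviation of a reading: 1.5 percentage points)

- given per volume of solution although it is solid: solid substrate
- the analysis behind the earlier runs scatters by 1.5 percentage points, standard deviation
- at the start none of the solid substrate is in solution

* target at 1.5 h, in percent of the solid substrate charged
* the change that raises the amount of target at 1.5 h, in percent of the solid substrate charged most ("none" if none brings more than 2 percentage points) (east / south-east / north-west / none)
* amount of target at 1.5 h, in percent of the solid substrate charged, after north-west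

- east: doubling the dissolution coefficient of the solid substrate, all else as stated
- south-east: doubling the amount of coupling partner, all else as stated
- north-west: doubling the solubility of the solid substrate, all else as stated

I build the flask one process at a time. With the main step alone, dissolved substrate plus coupling partner gives target, with the solid substrate as the limiting reagent at 0.050 M against 0.100 M, and the target should rise and then hold its level. The violet run instead peaks early at a reading of 15% and falls to 6% by 40.0 min, so a loss must be added.

A first-order loss repeats that factor of 2.50 every 20.0 min, which gives 0.960% at 80.0 min, yet the reading there is 4%. So I add a second-order decay, in which the target is consumed by something that falls in step with it. Its concentration then goes as one over time, and what carries over is the late product, target concentration times time: 144 mM·min. I read it from the green and ochre runs at 40.0 min, which have this flask's partner level.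

Putting it back into violet gives 2.40% at 120 min against a reading of 3%, with a scatter of 1.5 percentage points. For this flask it gives 3.20%. The product holds no term for solubility or dissolution, so I expect the same after north-west and after east. Violet, with more partner, reads 120 mM·min at 40.0 min, no gain, so my choice is none.

The forecast gives 4%, north-west as the best change and 7% after it, holding that “Doubling solubility directly doubles dissolved substrate”, and it parts from my reckoning on the last two.

The flask gives 3.00%, best change none, and 2.83% after north-west; the gains are −0.045 points for east, 1.1 points for south-east and −0.18 points for north-west.

    solid substrate ⇌ dissolved substrate, rate k1*(cs1 - [dissolved substrate]) while solid is left; crystals form when [dissolved substrate] > cs1 (solubility = 24.0 mM, k = 0.850 min⁻¹)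
    dissolved substrate + coupling partner ⇌ target (K = 5.90 L mol⁻¹, k = 1.20 L mol⁻¹ min⁻¹)
    dissolved substrate + target → side product A (k = 5.40 L mol⁻¹ min⁻¹)
    solid substrate + target → side product B (k = 0.920 L mol⁻¹ min⁻¹)

At 1.5 h this flask makes target at 0.407 of the rate at which it uses it up, with solid substrate at 0%. Its late product is 135 mM·min, against my 144 mM·min. For the same flask stopped at 25 min, the late product gives 11.5%, and the computed result is 10.4%.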